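**Retrosynthetic overview**
- The target is a depside. Its hindered ester joins ring A (2,4-dimethoxy-6-propylbenzoyl) to O3 of ring B (2,4-dihydroxy-6-propylbenzoic acid). It is reached from a tribenzyl-protected precursor by O-methylation of the ring A 2-hydroxyl and hydrogenolysis.
- The strategy rests on ring A: its C1 (acyl-bearing) and C6 (propyl-bearing) are the two alkyne carbons of a hex-2-ynoate ester on the ring B C3 oxygen. C2 to C5 come from a 1-methoxy-1-silyloxy diene, so the C1–C2 and C5–C6 bonds form in a Diels–Alder benzannulation.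
- The di-ortho-substituted aroyl ester is therefore never made by acylation. The ester bond is formed earlier from the unhindered ynoic acid and the ring B phenol.
- The ring B phenol comes from 5-propylresorcinol: formylation and oxidation give the carboxyl, and a second formylation at C3 followed by Baeyer–Villiger (Dakin-type) oxidation gives the C3 oxygen.
- Ring order: ring B is aromatic from the start; ring A is the only ring formed (step 9).

Key step: step 9

Remark: the target has no stereogenic element. The ketene acetal geometry of the diene is left open because it is lost on aromatization, and the two transient sp3 centres (in 6 and 15) are racemic and disappear.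

Step 1
Reactants: 1 5-propylbenzene-1,3-diol
Product: 3 2,4-dihydroxy-6-propylbenzaldehyde, via iminium chloride 2 (not isolated)
Conditions: POCl3, DMF, 0 °C to rt; then ice/H2O, 50 °C
Reagents that add atoms: N,N-dimethylformamide, CN(C)C=O; water, O
Why: Vilsmeier–Haack formylation attacks the resorcinol position para to one hydroxyl and ortho to the other, as with orcinol and olivetol, and the bulky chloroiminium ion avoids the position between the two hydroxyls.

Step 2
Reactants: 3 2,4-dihydroxy-6-propylbenzaldehyde
Product: 4 2,4-dihydroxy-6-propylbenzoic acid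
Conditions: NaClO2, NaH2PO4, DMSO/H2O, 0 °C to rt
Reagents that add atoms: sodium chlorite, [Na+].[O-]Cl=O
Why: Pinnick (Lindgren) oxidation with DMSO as the hypochlorous acid scavenger should convert the hydroxybenzaldehyde to the acid without phenol protection, the scavenger holding back ring chlorination.

Step 3
Reactants: 4 2,4-dihydroxy-6-propylbenzoic acid
Product: 5 benzyl 2,4-dihydroxy-6-propylbenzoate
Conditions: BnBr (1.05 equiv), KHCO3, DMF, rt
Reagents that add atoms: benzyl bromide, BrCc1ccccc1
Why: Carboxylate SN2 alkylation; bicarbonate ionizes only the carboxylic acid, so the phenols should stay free.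

Step 4
Reactants: 5 benzyl 2,4-dihydroxy-6-propylbenzoate
Product: 7 benzyl 3-formyl-2,4-dihydroxy-6-propylbenzoate, via alpha-chloro ether 6 (not isolated)
Conditions: Cl2CHOMe, TiCl4, CH2Cl2, -10 to 0 °C; then ice/1 M HCl
Reagents that add atoms: dichloromethyl methyl ether, COC(Cl)Cl; water, O
Why: Rieche formylation; titanium phenoxide chelation should direct the electrophile to C3, ortho to both hydroxyls (the haematommate pattern known for orsellinate esters), while C5 is screened by the propyl group.

Step 5
Reactants: 7 benzyl 3-formyl-2,4-dihydroxy-6-propylbenzoate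
Product: 8 benzyl 2,4-bis(benzyloxy)-3-formyl-6-propylbenzoate
Conditions: BnBr (3 equiv), K2CO3, DMF, 60 °C
Reagents that add atoms: benzyl bromide, BrCc1ccccc1
Why: Williamson etherification; excess benzyl bromide in warm DMF should alkylate both hydrogen-bonded phenols.

Step 6
Reactants: 8 benzyl 2,4-bis(benzyloxy)-3-formyl-6-propylbenzoate
Product: 10 benzyl 2,4-bis(benzyloxy)-3-hydroxy-6-propylbenzoate, via aryl formate 9 (not isolated)
Conditions: mCPBA, CH2Cl2, 0 °C to rt; then Et3N, MeOH, rt
Reagents that add atoms: 3-chloroperoxybenzoic acid, OOC(=O)c1cccc(Cl)c1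
Why: Baeyer–Villiger (Dakin-type) oxidation; the electron-rich di-ortho-alkoxy aryl group migrates in preference to hydride, and mild methanolysis cleaves the aryl formate while the hindered benzyl ester should survive.

Step 7
Reactants: 10 benzyl 2,4-bis(benzyloxy)-3-hydroxy-6-propylbenzoate; 11 hex-2-ynoic acid
Product: 12 benzyl 2,4-bis(benzyloxy)-3-(hex-2-ynoyloxy)-6-propylbenzoate
Conditions: DCC, DMAP (cat.), CH2Cl2, 0 °C to rt
Reagents that add atoms: none
Why: Steglich esterification; the slim sp-hybridized acyl unit should reach the phenol flanked by two benzyloxy groups, which a di-ortho-substituted aroyl unit would not do readily.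

Step 8
Reactants: 13 methyl (E)-3-methoxybut-2-enoate
Product: 14 1,3-dimethoxy-1-(trimethylsilyloxy)buta-1,3-diene
Conditions: LiN(iPr)2, THF, -78 °C; then Me3SiCl, -78 °C to rt; non-aqueous work-up, distillation
Reagents that add atoms: chlorotrimethylsilane, C[Si](C)(C)Cl
Why: Kinetic gamma-deprotonation of the vinylogous ester and O-silylation of the dienolate give the Brassard-type silyl ketene acetal diene.

Step 9
Reactants: 12 benzyl 2,4-bis(benzyloxy)-3-(hex-2-ynoyloxy)-6-propylbenzoate; 14 1,3-dimethoxy-1-(trimethylsilyloxy)buta-1,3-diene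
Product: 17 benzyl 2,4-bis(benzyloxy)-3-[(2-hydroxy-4-methoxy-6-propylbenzoyl)oxy]-6-propylbenzoate, via cycloadduct 15 (not isolated), via aryl silyl ether 16 (not isolated)
Conditions: 14 (3 equiv), PhMe, 120 °C, sealed tube; then 1 M HCl, THF, rt
Reagents that add atoms: none
Why: A normal-demand [4+2] cycloaddition (asynchronous concerted, or Mukaiyama–Michael addition followed by ring closure) joins the unsubstituted CH2 terminus of diene 14 to the propyl-bearing beta carbon of ynoate 12 and the ketene acetal carbon to the alpha carbon, giving 1,4-cyclohexadiene 15. The closest known reaction is the Diels–Alder benzannulation of 1-alkoxy-1-silyloxy-1,3-dienes with alk-2-ynoate esters to give resorcylates. Ring A closes as a six-membered carbocycle in this cycloaddition, which makes its C1–C2 and C5–C6 bonds; the mixed ketal carbon of 15 then loses methanol by 1,4-elimination across the ring CH2 to give aromatic silyl ether 16, which dilute acid cleaves to the hydrogen-bonded phenol 17. No stereocenter remains, since the ketal carbon of 15 is transient. The step needs regioselectivity (hydroxyl ortho to the acyl carbon, propyl on the other ortho position), which the matched polarization of the ynoate (electrophilic beta carbon) and the diene (nucleophilic CH2 terminus) should secure. The aryl ester makes the ynoate more electron-poor than an alkyl ester, and the two flanking benzyloxy groups shield its carbonyl from acyl transfer to the diene.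

Step 10
Reactants: 17 benzyl 2,4-bis(benzyloxy)-3-[(2-hydroxy-4-methoxy-6-propylbenzoyl)oxy]-6-propylbenzoate
Product: 18 benzyl 2,4-bis(benzyloxy)-3-[(2,4-dimethoxy-6-propylbenzoyl)oxy]-6-propylbenzoate
Conditions: MeI, K2CO3, dry DMF, rt to 40 °C
Reagents that add atoms: iodomethane, CI
Why: Williamson O-methylation of the chelated phenol; carbonate in a dry aprotic solvent should not be nucleophilic enough to cleave the hindered aryl ester.

Step 11
Reactants: 18 benzyl 2,4-bis(benzyloxy)-3-[(2,4-dimethoxy-6-propylbenzoyl)oxy]-6-propylbenzoate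
Product: 19 3-[(2,4-dimethoxy-6-propylbenzoyl)oxy]-2,4-dihydroxy-6-propylbenzoic acid
Conditions: H2 (1 atm), 10% Pd/C, EtOAc, rt
Reagents that add atoms: none
Why: Catalytic hydrogenolysis should cleave the two benzyl ethers and the benzyl ester and leave the aryl ester, the methyl ethers and both arenes intact; the non-nucleophilic solvent avoids transesterification of the depside.

**Compound list**
1 | 5-propylbenzene-1,3-diol | CCCc1cc(O)cc(O)c1 | starting material
2 | [(2,4-dihydroxy-6-propylphenyl)methylidene]dimethylammonium chloride | CCCc1cc(O)cc(O)c1C=[N+](C)C.[Cl-] | intermediate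
3 | 2,4-dihydroxy-6-propylbenzaldehyde | CCCc1cc(O)cc(O)c1C=O | intermediate
4 | 2,4-dihydroxy-6-propylbenzoic acid | CCCc1cc(O)cc(O)c1C(=O)O | intermediate
5 | benzyl 2,4-dihydroxy-6-propylbenzoate | CCCc1cc(O)cc(O)c1C(=O)OCc1ccccc1 | intermediate
6 | benzyl 3-[chloro(methoxy)methyl]-2,4-dihydroxy-6-propylbenzoate (racemic, transient) | CCCc1cc(O)c(C(Cl)OC)c(O)c1C(=O)OCc1ccccc1 | intermediate
7 | benzyl 3-formyl-2,4-dihydroxy-6-propylbenzoate | CCCc1cc(O)c(C=O)c(O)c1C(=O)OCc1ccccc1 | intermediate
8 | benzyl 2,4-bis(benzyloxy)-3-formyl-6-propylbenzoate | CCCc1cc(OCc2ccccc2)c(C=O)c(OCc2ccccc2)c1C(=O)OCc1ccccc1 | intermediate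
9 | benzyl 2,4-bis(benzyloxy)-3-(formyloxy)-6-propylbenzoate | CCCc1cc(OCc2ccccc2)c(OC=O)c(OCc2ccccc2)c1C(=O)OCc1ccccc1 | intermediate
10 | benzyl 2,4-bis(benzyloxy)-3-hydroxy-6-propylbenzoate | CCCc1cc(OCc2ccccc2)c(O)c(OCc2ccccc2)c1C(=O)OCc1ccccc1 | intermediate
11 | hex-2-ynoic acid | CCCC#CC(=O)O | starting material
12 | benzyl 2,4-bis(benzyloxy)-3-(hex-2-ynoyloxy)-6-propylbenzoate | CCCC#CC(=O)Oc1c(OCc2ccccc2)cc(CCC)c(C(=O)OCc2ccccc2)c1OCc1ccccc1 | intermediate
13 | methyl (E)-3-methoxybut-2-enoate | CO/C(C)=C/C(=O)OC | starting material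
14 | 1,3-dimethoxy-1-(trimethylsilyloxy)buta-1,3-diene (ketene acetal geometry open) | C=C(OC)C=C(OC)O[Si](C)(C)C | intermediate
15 | 2,6-bis(benzyloxy)-3-[(benzyloxy)carbonyl]-4-propylphenyl 4,6-dimethoxy-2-propyl-6-(trimethylsilyloxy)cyclohexa-1,4-diene-1-carboxylate (racemic, transient) | CCCC1=C(C(=O)Oc2c(OCc3ccccc3)cc(CCC)c(C(=O)OCc3ccccc3)c2OCc2ccccc2)C(OC)(O[Si](C)(C)C)C=C(OC)C1 | intermediate
16 | benzyl 2,4-bis(benzyloxy)-3-{[4-methoxy-6-propyl-2-(trimethylsilyloxy)benzoyl]oxy}-6-propylbenzoate | CCCc1cc(OC)cc(O[Si](C)(C)C)c1C(=O)Oc1c(OCc2ccccc2)cc(CCC)c(C(=O)OCc2ccccc2)c1OCc1ccccc1 | intermediate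
17 | benzyl 2,4-bis(benzyloxy)-3-[(2-hydroxy-4-methoxy-6-propylbenzoyl)oxy]-6-propylbenzoate | CCCc1cc(OC)cc(O)c1C(=O)Oc1c(OCc2ccccc2)cc(CCC)c(C(=O)OCc2ccccc2)c1OCc1ccccc1 | intermediate
18 | benzyl 2,4-bis(benzyloxy)-3-[(2,4-dimethoxy-6-propylbenzoyl)oxy]-6-propylbenzoate | CCCc1cc(OC)cc(OC)c1C(=O)Oc1c(OCc2ccccc2)cc(CCC)c(C(=O)OCc2ccccc2)c1OCc1ccccc1 | intermediate
19 | 3-[(2,4-dimethoxy-6-propylbenzoyl)oxy]-2,4-dihydroxy-6-propylbenzoic acid | CCCc1cc(OC)cc(OC)c1C(=O)Oc1c(O)cc(CCC)c(C(=O)O)c1O | target

**Step count and risks**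

Total step count: 11. Longest linear sequence: 10 steps (steps 1 to 7, then 9 to 11, from compound 1); the diene branch is one step (step 8).

Steps most likely to fail:

1. Step 9 (key step). The diene may undergo silyl migration or decomposition at the temperature that a beta-alkyl ynoate requires. Alternatively the addition may stop at the open-chain Michael stage or proceed with poor regiocontrol. The fallback gives up the benzannulation and forms the hindered ester by a known mixed-anhydride acylation; it sets out from aldehyde 3 and phenol 10 and comes back at 18. Aldehyde 3 is O-methylated twice (MeI, K2CO3, DMF) to 2,4-dimethoxy-6-propylbenzaldehyde F1. F1 is oxidized (NaClO2, NaH2PO4, 2-methylbut-2-ene, tBuOH/H2O) to 2,4-dimethoxy-6-propylbenzoic acid F2. F2 is condensed with phenol 10 by trifluoroacetic anhydride in toluene at rt, a method suited to electron-rich di-ortho-substituted acids, to give 18 directly; steps 7 to 10 then fall away.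

2. Step 4. Formylation may occur at C5 instead of C3, and TiCl4 may partly cleave the benzyl ester. The fallback sets out from 5 and comes back at 8. The non-chelated 4-hydroxyl is benzylated selectively (BnBr 1.0 equiv, K2CO3, acetone) to benzyl 4-(benzyloxy)-2-hydroxy-6-propylbenzoate F3. The single remaining phenol then directs a magnesium-mediated ortho-formylation (MgCl2, Et3N, paraformaldehyde, MeCN, reflux), whose only open ortho position is C3, to give benzyl 4-(benzyloxy)-3-formyl-2-hydroxy-6-propylbenzoate F4. Benzylation of the remaining phenol (BnBr, K2CO3, DMF, 60 °C) gives 8.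

3. Step 2. Hypochlorous acid formed during the chlorite oxidation may chlorinate the unprotected resorcinol ring, and the chelated, vinylogous-acid-like aldehyde may oxidize slowly. The fallback sets out from 3 and comes back at 5. Both phenols are protected (MOMCl, NaH, DMF) to give 2,4-bis(methoxymethoxy)-6-propylbenzaldehyde F5. Standard Pinnick oxidation (NaClO2, NaH2PO4, 2-methylbut-2-ene, tBuOH/H2O) gives 2,4-bis(methoxymethoxy)-6-propylbenzoic acid F6. Benzylation (BnBr, K2CO3, DMF) gives benzyl 2,4-bis(methoxymethoxy)-6-propylbenzoate F7, and the acetals are removed (HCl, MeOH, rt) to give 5.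

Further compounds
F1 | step 9 | 2,4-dimethoxy-6-propylbenzaldehyde | CCCc1cc(OC)cc(OC)c1C=O
F2 | step 9 | 2,4-dimethoxy-6-propylbenzoic acid | CCCc1cc(OC)cc(OC)c1C(=O)O
F3 | step 4 | benzyl 4-(benzyloxy)-2-hydroxy-6-propylbenzoate | CCCc1cc(OCc2ccccc2)cc(O)c1C(=O)OCc1ccccc1
F4 | step 4 | benzyl 4-(benzyloxy)-3-formyl-2-hydroxy-6-propylbenzoate | CCCc1cc(OCc2ccccc2)c(C=O)c(O)c1C(=O)OCc1ccccc1
F5 | step 2 | 2,4-bis(methoxymethoxy)-6-propylbenzaldehyde | CCCc1cc(OCOC)cc(OCOC)c1C=O
F6 | step 2 | 2,4-bis(methoxymethoxy)-6-propylbenzoic acid | CCCc1cc(OCOC)cc(OCOC)c1C(=O)O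
F7 | step 2 | benzyl 2,4-bis(methoxymethoxy)-6-propylbenzoate | CCCc1cc(OCOC)cc(OCOC)c1C(=O)OCc1ccccc1
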